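Amounts first: you have 0.080 M of Q to charge, and the decision is whether to give it 2.00 equiv of G or to spend 8.00 equiv, which pays if G moves the point where the flask stops.

the same everywhere: E 47 mM (held)

| run | Q | G | remark | time |
|---|---|---|---|---|
| dawn | 0.12 M | 2 equiv | run made earlier |  |
| flask | 0.080 M | 2.00 equiv |  | 4.0 min |

dawn run (percent of the Q charged)

| time / s | D / % | L / % |
|---|---|---|
| 10.0 | 24 | 45 |
| 20.0 | 59 | 41 |
| 40.0 | 93 | 9 |
| 80.0 | 94 | 7 |

(readings scatter by 1.5 percentage points)

- Q is a solid; its amount is given per volume of the solution
- at the start none of E is in solution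
- at the start none of Q is in solution
- L means what is dissolved; the solid is not counted in it

- amount of D in the flask at 4.0 min, in percent of the Q charged
- amount of L in the flask at 4.0 min, in percent of the Q charged
- concentration of Z at 4.0 min, in M

The dawn readings stood still from 40.0 s, with D at 93 % there and 94 % at 80.0 s, and the flask's 4.0 min is longer than that whole run, so I expect to read a stop (thermodynamic control), not a race. The last dawn reading gives 13.4 for the stop ratio, [D]/[L] once the flask stands still, though the L in it carries a scatter of 1.5 percentage points, so this is a loose reading.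

My reckoning takes L + Z ⇌ D, so the stop ratio is an equilibrium constant times [Z], and it takes Z as fed from the held gas up to 47 mM. On this scheme the last dawn reading puts 0.113 M of Z into D, more than one such filling, so I suppose the gas refills it. The stop ratio then contains neither Q nor G, and in the flask I expect L at 6.94 %, D at 93.1 % and [Z] at 0.047 M. I would charge 2.00 equiv of G and leave it at that.

The forecast gives 91 % of D, 9.5 % of L and 0.085 M of Z, on the ground “I assume L + Z ⇌ D, with Z formed from G and the held gas E”. Its [Z] follows G, while mine stays at the gas's value.

The flask at 4.0 min gives 96.1 % of D, 3.93 % of L and 0.0470 M of Z.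

    L + Z ⇌ D (K = 520 M⁻¹, k = 10.0 M⁻¹ s⁻¹)
    G + Z ⇌ J (K = 18.0 M⁻¹, k = 20.0 M⁻¹ s⁻¹)
    E ⇌ Z, rate k3*(csat - [Z]) (kL = 0.160 s⁻¹)
    Q ⇌ L, rate k4*(cs4 - [L]) while solid is left; crystals form when [L] > cs4 (solubility = 0.0700 M, k = 0.320 s⁻¹)

That [Z] equals the saturation value of E, with 54 % of the G charge left unbound. The flask's stop ratio is 24.4, and the equilibrium constant of L + Z ⇌ D times [Z] is 24.4, whereas the 13.4 I carried from the last dawn reading had put L at 6.94 %. The neighbour flask with 8.00 equiv of G stops at about the same ratio, 24.5, with 96.1 % of D and 3.93 % of L.

The numbers in the tables are calculated on assumed constants; noise was put on by code.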